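The numbers in the tables are calculated on assumed constants; noise was put on by code.

Percent of the J charged is the unit of these readings, and the number asked is a ratio of two of them, so we build that ratio up one process at a time.

| flask | J | Q | Z | remark | time |
|---|---|---|---|---|---|
| south-east | 0.10 M | 0.15 M | 1 mM | run made earlier |  |
| south-west | 0.10 M | 0.10 M | 1 mM | run made earlier |  |
| south | 0.10 M | 0.22 M | 1 mM | run made earlier |  |
| west | 0.10 M | 0.15 M | 2 mM | run made earlier |  |
| larch | 0.10 M | 0.150 M (in portions, 5, over 2.5 h) | 1.0 mM | first portion at the start, last at 2.5 h | 4.0 h |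
| elm | 0.10 M (fed, over 2.5 h) | 0.150 M | 1.0 mM | all else is in the flask from the start; the feed brings no volume worth counting | 4.0 h |
| alder | 0.10 M | 0.150 M (fed, over 2.5 h) | 1.0 mM | all else is in the flask from the start; the feed brings no volume worth counting | 4.0 h |
| birch | 0.10 M | 0.150 M | 1.0 mM | everything together at the start | 4.0 h |

- south-east (time / h: G / %, D / %): 0.333: 52.2, 33.3; 0.667: 47.8, 32.1; 1.00: 45.3, 31.1; 1.33: 43.1, 27.0; 1.50: 41.3, 26.1; 2.00: 38.7, 27.0; 2.50: 36.6, 26.1
- south-west (time / h: G / %, D / %): 0.500: 51.5, 32.9; 1.00: 52.6, 35.3; 1.50: 50.1, 32.8; 2.50: 51.2, 34.7; 3.00: 53.1, 35.3; 4.00: 52.5, 34.7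
- south (time / h: G / %, D / %): 0.333: 42.4, 30.5; 0.500: 39.3, 27.2; 0.667: 33.7, 27.1; 1.00: 28.2, 19.7; 1.50: 20.9, 14.4; 2.50: 16.2, 11.9; 4.00: 10.0, 6.5
- west (time / h: G / %, D / %): 0.333: 52.6, 36.0; 0.667: 47.7, 32.0; 1.00: 45.6, 30.6; 2.00: 38.1, 26.0; 4.00: 33.9, 23.0

(scatter of a reading: 1 percentage point)

- which flask leads in share of G in G plus D ("all alike" within 1.5 percentage points) (larch / elm / alder / birch / all alike)
- share of G in G plus D at the end, larch
- share of G in G plus D at the end, elm
- share of G in G plus D at the end, alder
- share of G in G plus D at the end, birch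

- the numbers in the tables scatter by 1 percentage point (one standard deviation)

Take the main step first: J and Q make product, and with Q equal to J, the south-west run shows that step with little after it. G plus D reads 84.4% at 0.500 h and 87.2% at 4.00 h, flat within the scatter. From this run we define the split s, the summed G over the summed G plus D, 60.2%.

Now add the second process: Q beyond J, the limiting reagent, eats G plus D and turns it into something we don't read. By whole charge, the new recipes carry a surplus of Q over J of 0.0500 M. Does this drain move s? We put s back into the draining south-east run, whose pooled split reads 60.1%, so the drain takes G and D in step. The south run, with a surplus of 0.120 M, reads 58.1%, a gap of 2 percentage points from s. Its surplus by whole charge is larger than that of the new recipes, so we don't carry the gap over. Last comes Z: doubled in the west run, the split reads 59.6%, a gap of 0.60 points from s. We commit to s for each flask, and so to no leader.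

The forecast gave all alike, with larch 60%, elm 59.5%, alder 60.2% and birch 59.7%, on the ground that “Q dosing therefore should change little”. The flasks give larch 60.0%, elm 60.2%, alder 60.0% and birch 60.2%: all alike.

    J + Q + Z → Z + G (k = 3900 M⁻² min⁻¹)
    Q + G → L (k = 0.230 M⁻¹ min⁻¹)
    G + Z ⇌ D + Z, rate k3*[Z]*[G] forward; the back reaction follows from the equilibrium constant (K = 0.660, k = 130 M⁻¹ min⁻¹)

A further larch with Z at 6.0 × 10⁻⁴ M holds L at 35.3%, so s puts its G at 38.9%, and it holds 38.7%. Larch itself is not at rest at 4.00 h: 10% of its Q stands, which is 15.3% of the J charged and can still go into L, and by s G's part of that amount is 9.21%. After 40.0 h larch holds Q at 0%, L at 50.0% against 34.7%, G at 30.1% against 39.2%, D at 19.9% against 26.1%, and its share stands at 60.2%.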